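**Retrosynthetic overview**

1. Labdane numbering is used (ring A = C1–C5 and C10; ring B = C5–C10; C11 on C9, C17 on C8, C20 = methyl on C10). Endgame: the C17 alcohol is oxidised last; C12–C16 come from a C11 iodide by acetoacetate γ-alkylation, (E)-enol triflate formation and Stille hydroxymethylation (13E).
2. The C6=C7 bond and the C8 stereocentre come from reductive 1,3-transposition of a 6-oxo-7-ene tosylhydrazone (hydride to C6 anti to CH3-20, suprafacial hydrogen delivery to C8).
3. Key disconnection: the 6-oxo-7-ene ring B ⇒ cis-fused cyclobutanone (C6(=O)–C5–C10–C9) + terminal alkyne HC7≡C8–C17H2OPMB; nickel-catalysed insertion of the alkyne into the C6–C9 bond makes C6–C7 and C8–C9 together. Enabling feature: the C6–C5–C10–C9 edge of ring B can be closed to a strained four-membered ketone on ring A. Its C6–C9 bond is the only accessible acyl–alkyl bond, because C5 lies between the quaternary C4 and C10, and the C7–C8(–C17) unit maps onto a propargyl ether.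
4. Cyclobutanone ⇒ intramolecular keteniminium–alkene [2+2] cycloaddition of an open-chain amide. This closes ring A and the four-membered ring at once and sets C10 (C2-symmetric auxiliary) and C9 ((E)-alkene geometry).
5. Ring order: ring A plus cyclobutane (step 6), then ring B by two-carbon ring expansion (step 7). The open chain comes from 5-chloropent-1-yne (carboalumination) and isopropylidene Meldrum's acid.

Key step: step 7

Remark: "syn" and "anti" refer to the face of the bicycle that carries CH3-20; the absolute configuration of every bicyclic compound is that of its SMILES (ent-labdane series).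
Assumption: the enantiomer of amine 11 is taken to be the one that directs the cycloaddition to the C10 configuration shown; both enantiomers are commercially available.

**Route**

Step 1
Reactants: 1 5-chloropent-1-yne
Product: 4 (E)-6-chloro-3-methylhex-2-en-1-ol, via alkenylalane 2 (not isolated), via lithium aluminate 3 (not isolated)
Conditions: Me3Al, Cp2ZrCl2 (0.2 equiv), CH2Cl2, 0 °C→rt; n-BuLi, THF, −78 °C; (CH2O)n, −78 °C→rt; aq. HCl
Reagents that add atoms: trimethylaluminium C[Al](C)C; paraformaldehyde (as formaldehyde) C=O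
Why: Zirconium-catalysed Negishi carboalumination adds CH3 and Al syn across the alkyne with Al on the terminal carbon, and the aluminate is hydroxymethylated with retention, so the (E)-trisubstituted alkene (future C10=C9 with CH3-20 cis to C11) should form as one isomer.

Step 2
Reactants: 4 (E)-6-chloro-3-methylhex-2-en-1-ol
Product: 5 (E)-tert-butyl[(6-chloro-3-methylhex-2-en-1-yl)oxy]diphenylsilane
Conditions: TBDPSCl, imidazole, CH2Cl2, rt
Reagents that add atoms: tert-butyl(chloro)diphenylsilane CC(C)(C)[Si](Cl)(c1ccccc1)c1ccccc1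
Why: Silyl ether formation at the primary allylic alcohol; the TBDPS group should survive Grignard formation, triflic anhydride and nickel catalysis until it is removed with fluoride.

Step 3
Reactants: 5 (E)-tert-butyl[(6-chloro-3-methylhex-2-en-1-yl)oxy]diphenylsilane; 6 2,2-dimethyl-5-(propan-2-ylidene)-1,3-dioxane-4,6-dione (isopropylidene Meldrum's acid)
Product: 8 5-{(E)-8-[(tert-butyldiphenylsilyl)oxy]-2,6-dimethyloct-6-en-2-yl}-2,2-dimethyl-1,3-dioxane-4,6-dione, via Grignard reagent 7 (not isolated)
Conditions: Mg, BrCH2CH2Br (cat.), THF, 65 °C; then 6, THF, 0 °C; aq. HCl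
Reagents that add atoms: none
Why: Conjugate (Michael) addition of the primary Grignard reagent to the doubly activated alkylidene Meldrum's acid builds the quaternary gem-dimethyl carbon C4 without creating a stereocentre.

Step 4
Reactants: 8 5-{(E)-8-[(tert-butyldiphenylsilyl)oxy]-2,6-dimethyloct-6-en-2-yl}-2,2-dimethyl-1,3-dioxane-4,6-dione
Product: 10 (E)-9-[(tert-butyldiphenylsilyl)oxy]-3,3,7-trimethylnon-7-enoic acid, via malonic acid 9 (not isolated)
Conditions: pyridine/H2O (10:1), 100 °C
Reagents that add atoms: water O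
Why: Hydrolytic opening of the Meldrum's acid ring gives the malonic acid, which loses CO2 on heating (malonic acid decarboxylation) and leaves the C5–C6 acetic acid unit.

Step 5
Reactants: 10 (E)-9-[(tert-butyldiphenylsilyl)oxy]-3,3,7-trimethylnon-7-enoic acid; 11 trans-2,5-dimethylpyrrolidine (the enantiomer that delivers the drawn C10 configuration in step 6)
Product: 13 (E)-9-[(tert-butyldiphenylsilyl)oxy]-1-(trans-2,5-dimethylpyrrolidin-1-yl)-3,3,7-trimethylnon-7-en-1-one, via acid chloride 12 (not isolated)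
Conditions: (COCl)2, DMF (cat.), CH2Cl2, 0 °C→rt; then 11, Et3N, DMAP (cat.), 0 °C→rt
Reagents that add atoms: none
Why: Acid chloride formation and Schotten–Baumann-type amidation attach the C2-symmetric amine that serves as chiral auxiliary for the cycloaddition.

Step 6
Reactants: 13 (E)-9-[(tert-butyldiphenylsilyl)oxy]-1-(trans-2,5-dimethylpyrrolidin-1-yl)-3,3,7-trimethylnon-7-en-1-one
Product: 16 cis-fused cyclobutanone 8-{[(tert-butyldiphenylsilyl)oxy]methyl}-1,5,5-trimethylbicyclo[4.2.0]octan-7-one (H-6 and the 8-CH2OSi group both syn to CH3-1), via keteniminium triflate 14 (not isolated), via cyclobutaniminium triflate 15 (not isolated)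
Conditions: Tf2O, 2,6-di-tert-butyl-4-methylpyridine, ClCH2CH2Cl, 0 °C→80 °C; then aq. NaHCO3, 60 °C
Reagents that add atoms: water O
Why: O-Triflation and elimination give the keteniminium ion, which undergoes intramolecular keteniminium–alkene [2+2] cycloaddition in which C6 bonds to the less substituted alkene carbon C9 and C5 closes onto the tertiary C10, so that ring A and the cis-fused cyclobutane form together, the (E)-alkene places C11 syn to CH3-20 and the auxiliary selects the alkene face (C10); hydrolysis frees the ketone.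

Step 7
Reactants: 16 cis-fused cyclobutanone; 17 1-methoxy-4-[(prop-2-yn-1-yloxy)methyl]benzene (4-methoxybenzyl propargyl ether)
Product: 18 cis-fused 6-oxo-7-ene (ring-B cyclohexenone; 8-CH2OPMB; 9-CH2OTBDPS; H5 and C11 both syn to CH3-20)
Conditions: Ni(cod)2 (10 mol %), PCy3 (20 mol %), toluene, 100 °C, 17 (2 equiv) added over 6 h
Reagents that add atoms: none
Why: Proposed new method: zerovalent nickel should couple the strained C6 carbonyl and the alkyne by oxidative cyclisation (C6–C7 bond, with the CH terminus of 17 next to the crowded carbonyl carbon and the CH2OPMB-bearing carbon on nickel), after which β-carbon elimination of the C6–C9 bond releases the four-ring strain and C(sp2)–C(sp3) reductive elimination forms C8–C9; the closest known reaction type is the nickel-catalysed insertion of internal alkynes into the acyl–CH2 bond of 3-substituted cyclobutanones to give cyclohex-2-enones. Ring B is closed as a six-membered ring by this formal [4+2] ring expansion (two-carbon insertion into C6–C9, the last bond being made by reductive elimination from a seven-membered nickelacycle), while ring A is untouched. No new stereocentre is made: C9 should migrate with retention because both elementary steps retain configuration at the alkyl carbon, and C5 and C10 are not involved, so the cis fusion of 16 is carried into 18. The step needs cleavage of C6–C9 and not C6–C5, which the substrate secures because C5 lies between the quaternary C4 and C10 while C9 carries only a CH2 group, and it needs the head-to-tail alkyne orientation, which the size difference between H and CH2OPMB at the hindered carbonyl carbon should secure. Slow addition of 17 is meant to suppress alkyne oligomerisation, and reductive elimination is expected to outrun β-hydride or β-silyloxy elimination at C9.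

Step 8
Reactants: 18 cis-fused 6-oxo-7-ene
Product: 20 trans-fused 6-oxo-7-ene (C5 epimer of 18; H5 anti to CH3-20), via lithium dienolate 19 (not isolated)
Conditions: LDA, THF, −78→−40 °C; AcOH, −78 °C
Reagents that add atoms: none
Why: Kinetic α′-deprotonation of the enone gives the cross-conjugated dienolate without touching the γ-hydrogen at C9, and C-protonation at C5 from the face anti to CH3-20 and the axial C4 methyl should give the trans ring fusion (enolate protonation; also the thermodynamically preferred fusion).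

Step 9
Reactants: 20 trans-fused 6-oxo-7-ene
Product: 21 tosylhydrazone of 20 (C6=N–NHTs)
Conditions: TsNHNH2, PPTS (cat.), EtOH, 70 °C
Reagents that add atoms: 4-methylbenzenesulfonohydrazide Cc1ccc(cc1)S(=O)(=O)NN
Why: Acid-catalysed condensation of the enone carbonyl with tosylhydrazide gives the α,β-unsaturated tosylhydrazone needed for the reductive transposition.

Step 10
Reactants: 21 tosylhydrazone of 20
Product: 24 Δ6-alkene (trans-decal-6-ene core; 8-CH2OPMB anti to CH3-20; 9-CH2OTBDPS syn to CH3-20), via N-boryl hydrazine 22 (not isolated), via allylic diazene 23 (not isolated)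
Conditions: catecholborane, CHCl3, 0 °C; then NaOAc·3H2O, 60 °C
Reagents that add atoms: none
Why: Reductive 1,3-transposition of an enone tosylhydrazone: catecholborane should reduce C=N from the face anti to CH3-20 and the axial C4 methyl, acetate-induced loss of sulfinate gives the allylic diazene on the CH3-20 face, and its retro-ene loss of N2 moves the double bond to C6=C7 while delivering hydrogen suprafacially to C8 on that same face, which places CH2OPMB anti to CH3-20 and trans to the C9 substituent.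

Step 11
Reactants: 24 Δ6-alkene
Product: 25 C11 alcohol (9-CH2OH; 8-CH2OPMB)
Conditions: TBAF, THF, rt; aq. NH4Cl
Reagents that add atoms: none
Why: Fluoride-mediated desilylation cleaves the TBDPS ether while the PMB ether is inert.

Step 12
Reactants: 25 C11 alcohol
Product: 26 C11 iodide (9-CH2I; 8-CH2OPMB)
Conditions: I2, PPh3, imidazole, CH2Cl2, 0 °C→rt
Reagents that add atoms: iodine II
Why: Appel-type iodination converts the primary alcohol into the iodide by SN2 at C11 without touching a stereocentre.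

Step 13
Reactants: 26 C11 iodide; 27 tert-butyl 3-oxobutanoate
Product: 29 tert-butyl β-keto ester (C9–CH2CH2C(=O)CH2CO2tBu; C11–C15), via acetoacetate dianion 28 (not isolated)
Conditions: 27 (3 equiv), NaH, THF, 0 °C; n-BuLi, 0 °C; then 26, DMPU, 0 °C→rt; aq. NH4Cl
Reagents that add atoms: none
Why: γ-Alkylation of the acetoacetate dianion (SN2 at the primary iodide) installs C12–C15 as the β-keto ester in one step.

Step 14
Reactants: 29 tert-butyl β-keto ester
Product: 30 (E)-enol triflate (13-OTf trans to the C15 ester)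
Conditions: Tf2O, aq. Me4NOH, hexanes, 5 °C
Reagents that add atoms: trifluoromethanesulfonic anhydride O=S(=O)(OS(=O)(=O)C(F)(F)F)C(F)(F)F
Why: O-Sulfonylation of the non-chelated tetramethylammonium enolate of the β-keto ester should give the (E)-enol triflate, which fixes the later 13E geometry.

Step 15
Reactants: 30 (E)-enol triflate; 31 (tributylstannyl)methanol
Product: 32 (13E)-16-hydroxy tert-butyl ester
Conditions: Pd(PPh3)4 (5 mol %), LiCl, 1,4-dioxane, 90 °C
Reagents that add atoms: none
Why: Stille coupling transfers the hydroxymethyl group from tin with retention of the enol triflate geometry, so CH2OH ends trans to the ester.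

Step 16
Reactants: 32 (13E)-16-hydroxy tert-butyl ester
Product: 33 (13E)-16-acetoxy tert-butyl ester
Conditions: Ac2O, pyridine, DMAP (cat.), CH2Cl2, 0 °C
Reagents that add atoms: acetic anhydride CC(=O)OC(C)=O
Why: DMAP-catalysed acetylation of the only free hydroxyl gives the C16 acetate.

Step 17
Reactants: 33 (13E)-16-acetoxy tert-butyl ester
Product: 34 (13E)-16-acetoxy-17-hydroxy acid
Conditions: TFA/CH2Cl2 (1:4), anisole, 0 °C→rt; then aq. NaHCO3, MeOH, 0 °C; acidify to pH 4
Reagents that add atoms: none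
Why: Acidolysis removes the tert-butyl ester as isobutene and the PMB ether as the anisole-trapped benzyl cation in one operation, while the allylic acetate of the electron-poor alkene and both C=C bonds should stay intact.

Step 18
Reactants: 34 (13E)-16-acetoxy-17-hydroxy acid
Product: 35 target (5R,8S,9R,10S,13E)-16-acetoxy-17-oxolabda-6,13-dien-15-oic acid
Conditions: Dess–Martin periodinane, NaHCO3, CH2Cl2, 0 °C
Reagents that add atoms: none
Why: Dess–Martin oxidation of the primary alcohol under buffered, non-basic conditions should give the β,γ-unsaturated aldehyde without epimerisation at C8 or migration of the C6=C7 bond into conjugation.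

**Compound list**

1 | 5-chloropent-1-yne | ClCCCC#C | starting material
2 | (E)-(5-chloro-2-methylpent-1-en-1-yl)dimethylalane | C[Al](C)/C=C(\C)CCCCl | intermediate
3 | lithium butyl[(E)-5-chloro-2-methylpent-1-en-1-yl]dimethylaluminate | [Li+].CCCC[Al-](C)(C)/C=C(\C)CCCCl | intermediate
4 | (E)-6-chloro-3-methylhex-2-en-1-ol | OC/C=C(\C)CCCCl | intermediate
5 | (E)-tert-butyl[(6-chloro-3-methylhex-2-en-1-yl)oxy]diphenylsilane | CC(C)(C)[Si](OC/C=C(\C)CCCCl)(c1ccccc1)c1ccccc1 | intermediate
6 | 2,2-dimethyl-5-(propan-2-ylidene)-1,3-dioxane-4,6-dione (isopropylidene Meldrum's acid) | CC(C)=C1C(=O)OC(C)(C)OC1=O | starting material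
7 | {(E)-6-[(tert-butyldiphenylsilyl)oxy]-4-methylhex-4-en-1-yl}magnesium chloride | Cl[Mg]CCC/C(C)=C/CO[Si](c1ccccc1)(c1ccccc1)C(C)(C)C | intermediate
8 | 5-{(E)-8-[(tert-butyldiphenylsilyl)oxy]-2,6-dimethyloct-6-en-2-yl}-2,2-dimethyl-1,3-dioxane-4,6-dione | CC1(C)OC(=O)C(C(=O)O1)C(C)(C)CCC/C(C)=C/CO[Si](c1ccccc1)(c1ccccc1)C(C)(C)C | intermediate
9 | 2-{(E)-8-[(tert-butyldiphenylsilyl)oxy]-2,6-dimethyloct-6-en-2-yl}propanedioic acid | OC(=O)C(C(=O)O)C(C)(C)CCC/C(C)=C/CO[Si](c1ccccc1)(c1ccccc1)C(C)(C)C | intermediate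
10 | (E)-9-[(tert-butyldiphenylsilyl)oxy]-3,3,7-trimethylnon-7-enoic acid | OC(=O)CC(C)(C)CCC/C(C)=C/CO[Si](c1ccccc1)(c1ccccc1)C(C)(C)C | intermediate
11 | trans-2,5-dimethylpyrrolidine (one enantiomer; the structures of 11 and 13–15 do not show the hand of the auxiliary) | CC1CCC(C)N1 | starting material
12 | (E)-9-[(tert-butyldiphenylsilyl)oxy]-3,3,7-trimethylnon-7-enoyl chloride | ClC(=O)CC(C)(C)CCC/C(C)=C/CO[Si](c1ccccc1)(c1ccccc1)C(C)(C)C | intermediate
13 | (E)-9-[(tert-butyldiphenylsilyl)oxy]-1-(trans-2,5-dimethylpyrrolidin-1-yl)-3,3,7-trimethylnon-7-en-1-one | CC1CCC(C)N1C(=O)CC(C)(C)CCC/C(C)=C/CO[Si](c1ccccc1)(c1ccccc1)C(C)(C)C | intermediate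
14 | keteniminium triflate derived from 13 (N=C=C cumulene on the trans-2,5-dimethylpyrrolidinium nitrogen) | CC1CCC(C)[N+]1=C=CC(C)(C)CCC/C(C)=C/CO[Si](c1ccccc1)(c1ccccc1)C(C)(C)C.[O-]S(=O)(=O)C(F)(F)F | intermediate
15 | cyclobutaniminium triflate (iminium salt of ketone 16 with the auxiliary) | CC(C)(C)[Si](OC[C@@H]1C(=[N+]3C(C)CCC3C)[C@H]2C(C)(C)CCC[C@@]12C)(c4ccccc4)c5ccccc5.[O-]S(=O)(=O)C(F)(F)F | intermediate
16 | cis-fused 8-{[(tert-butyldiphenylsilyl)oxy]methyl}-1,5,5-trimethylbicyclo[4.2.0]octan-7-one; H-6, CH3-1 and the 8-CH2OSi group on one face (labdane: C6 ketone, H5 and C11 syn to CH3-20) | CC(C)(C)[Si](OC[C@@H]1C(=O)[C@H]2C(C)(C)CCC[C@@]12C)(c3ccccc3)c4ccccc4 | intermediate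
17 | 1-methoxy-4-[(prop-2-yn-1-yloxy)methyl]benzene | C#CCOCc1ccc(OC)cc1 | starting material
18 | cis-fused 4-{[(tert-butyldiphenylsilyl)oxy]methyl}-3-{[(4-methoxybenzyl)oxy]methyl}-4a,8,8-trimethyl-4a,5,6,7,8,8a-hexahydronaphthalen-1(4H)-one; H-8a and the 4-substituent syn to CH3-4a (labdane: 6-oxo-7-ene, H5 syn to CH3-20) | CC(C)(C)[Si](OC[C@@H]1C(COCc3ccc(OC)cc3)=CC(=O)[C@H]2C(C)(C)CCC[C@@]12C)(c4ccccc4)c5ccccc5 | intermediate
19 | lithium cross-conjugated dienolate of 18 (C5=C6–O−, C7=C8) | [Li+].CC(C)(C)[Si](OC[C@@H]1C(COCc3ccc(OC)cc3)=CC([O-])=C2C(C)(C)CCC[C@@]12C)(c4ccccc4)c5ccccc5 | intermediate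
20 | trans-fused enone, as 18 but H-8a anti to CH3-4a (labdane: 6-oxo-7-ene, H5 anti to CH3-20) | CC(C)(C)[Si](OC[C@@H]1C(COCc3ccc(OC)cc3)=CC(=O)[C@@H]2C(C)(C)CCC[C@@]12C)(c4ccccc4)c5ccccc5 | intermediate
21 | 4-methylbenzenesulfonohydrazone of 20 at C6 (NHTs on the C7 side) | CC(C)(C)[Si](OC[C@@H]1C(COCc3ccc(OC)cc3)=C/C(=N\NS(=O)(=O)c6ccc(C)cc6)[C@@H]2C(C)(C)CCC[C@@]12C)(c4ccccc4)c5ccccc5 | intermediate
22 | N-(1,3,2-benzodioxaborol-2-yl)-N′-tosylhydrazine at C6 of the 7-ene (C6–N syn to CH3-20) | CC(C)(C)[Si](OC[C@@H]1C(COCc3ccc(OC)cc3)=C[C@H](N(NS(=O)(=O)c6ccc(C)cc6)B7Oc8ccccc8O7)[C@@H]2C(C)(C)CCC[C@@]12C)(c4ccccc4)c5ccccc5 | intermediate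
23 | allylic diazene (C6–N=NH syn to CH3-20, C7=C8) | CC(C)(C)[Si](OC[C@@H]1C(COCc3ccc(OC)cc3)=C[C@H](N=N)[C@@H]2C(C)(C)CCC[C@@]12C)(c4ccccc4)c5ccccc5 | intermediate
24 | Δ6-alkene: trans-fused 4,4,10-trimethyldecal-6-ene (labdane numbering) with 8-CH2OPMB anti to CH3-20 and 9-CH2OTBDPS syn to CH3-20 | CC(C)(C)[Si](OC[C@@H]1[C@@H](COCc3ccc(OC)cc3)C=C[C@@H]2C(C)(C)CCC[C@@]12C)(c4ccccc4)c5ccccc5 | intermediate
25 | C11 alcohol: as 24 with 9-CH2OH | OC[C@@H]1[C@@H](COCc3ccc(OC)cc3)C=C[C@@H]2C(C)(C)CCC[C@@]12C | intermediate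
26 | C11 iodide: as 24 with 9-CH2I | IC[C@@H]1[C@@H](COCc3ccc(OC)cc3)C=C[C@@H]2C(C)(C)CCC[C@@]12C | intermediate
27 | tert-butyl 3-oxobutanoate | CC(=O)CC(=O)OC(C)(C)C | starting material
28 | sodium lithium dianion of tert-butyl 3-oxobutanoate | [Na+].[Li+].[CH2-]C(=O)[CH-]C(=O)OC(C)(C)C | intermediate
29 | tert-butyl 3-oxo-5-(bicyclic C9 unit)pentanoate (labdane C11–C15 β-keto ester; core as 24 with 8-CH2OPMB) | CC(C)(C)OC(=O)CC(=O)CC[C@@H]1[C@@H](COCc3ccc(OC)cc3)C=C[C@@H]2C(C)(C)CCC[C@@]12C | intermediate
30 | tert-butyl (E)-3-[(trifluoromethylsulfonyl)oxy]pent-2-enoate bearing the bicyclic C9 unit at C5 (OTf trans to the ester) | CC(C)(C)OC(=O)/C=C(/OS(=O)(=O)C(F)(F)F)CC[C@@H]1[C@@H](COCc3ccc(OC)cc3)C=C[C@@H]2C(C)(C)CCC[C@@]12C | intermediate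
31 | (tributylstannyl)methanol | OC[Sn](CCCC)(CCCC)CCCC | starting material
32 | tert-butyl (13E)-16-hydroxy-17-[(4-methoxybenzyl)oxy]labda-6,13-dien-15-oate (ent series) | CC(C)(C)OC(=O)/C=C(/CO)CC[C@@H]1[C@@H](COCc3ccc(OC)cc3)C=C[C@@H]2C(C)(C)CCC[C@@]12C | intermediate
33 | tert-butyl (13E)-16-acetoxy-17-[(4-methoxybenzyl)oxy]labda-6,13-dien-15-oate (ent series) | CC(=O)OC/C(=C/C(=O)OC(C)(C)C)CC[C@@H]1[C@@H](COCc3ccc(OC)cc3)C=C[C@@H]2C(C)(C)CCC[C@@]12C | intermediate
34 | (13E)-16-acetoxy-17-hydroxylabda-6,13-dien-15-oic acid (ent series) | CC(=O)OC/C(=C/C(=O)O)CC[C@@H]1[C@@H](CO)C=C[C@@H]2C(C)(C)CCC[C@@]12C | intermediate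
35 | (5R,8S,9R,10S,13E)-16-acetoxy-17-oxolabda-6,13-dien-15-oic acid | CC(=O)OC/C(=C/C(=O)O)CC[C@@H]1[C@@H](C=O)C=C[C@@H]2C(C)(C)CCC[C@@]12C | target

**Step count and risks**

Total step count: 18. Longest linear sequence: 18 steps (1 → 35).

Steps most likely to fail:

1. Step 7 (Proposed new method). What may go wrong: nickel-catalysed oligomerisation of the terminal alkyne may outrun carbonyl–alkyne oxidative cyclisation at the hindered ketone; β-carbon elimination may fail or take the C6–C5 bond; β-hydride or β-silyloxy elimination at C9 may intercept the nickelacycle. Fallback with known reaction types, setting out from 16 and coming back at 24: condensation of 16 with pyrrolidine (TiCl4, toluene) should give the C6=C9 pyrrolidine enamine F1. Dimethyl acetylenedicarboxylate then adds by the classical enamine–alkyne [2+2] cycloaddition, the aminocyclobutene opens with two-carbon ring expansion (again forming C6–C7 and C8–C9 together), and aqueous acid hydrolysis should give the ring-B β-keto diester F2. Krapcho demethoxycarbonylation (LiCl, wet DMSO, 150 °C) removes the C7 ester to give the cis-fused keto ester F3, and NaOMe in MeOH equilibrates C5 to the trans-fused keto ester F4. Hydrogenation of the tetrasubstituted C8=C9 enoate (H2, [Ir(cod)(PCy3)(py)]PF6, CH2Cl2) from the face anti to CH3-20 sets H9 and should give the C8-axial ester F5, which NaOMe equilibrates to the equatorial ester F6. Kinetic enolisation toward C7 and triflation (KHMDS, PhNTf2) gives the enol triflate F7, Pd(OAc)2/PPh3 with HCO2H and Bu3N reduces it to the Δ6 ester F8, and DIBAL-H gives the primary alcohol F9. 4-Methoxybenzyl trichloroacetimidate with catalytic acid then returns 24.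

2. Step 8. What may go wrong: deprotonation at the shielded C5–H may be too slow, competing γ-deprotonation may scramble C9, or proton transfer to the enolate may be unselective. Fallback, setting out from 18 and coming back at 20: LDA in the presence of Me3SiCl (internal quench) traps the C5 enolate irreversibly as the cross-conjugated trimethylsilyl dienol ether F10, which is purified and then protodesilylated at −78 °C with acetic acid-buffered tetrabutylammonium fluoride, so that C-protonation at C5 occurs as a separate, tunable event from the face anti to CH3-20.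

3. Step 13. What may go wrong: SN2 displacement at the β-branched, neopentyl-like C11 iodide may be too slow, so that elimination, O-alkylation or recovery of iodide dominates. Fallback, setting out from 25 and coming back at 29: Dess–Martin oxidation of 25 gives the C11 aldehyde F11; Wittig olefination with methyl (triphenyl-λ5-phosphanylidene)acetate gives the (E)-enoate F12; conjugate reduction with magnesium in methanol (the isolated C6=C7 bond is inert) gives the saturated methyl ester F13; crossed Claisen condensation with the lithium enolate of tert-butyl acetate gives 29.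

**Further compounds**

F1 | step 7 | 1-[cis-fused 8-{[(tert-butyldiphenylsilyl)oxy]methyl}-1,5,5-trimethylbicyclo[4.2.0]oct-7-en-7-yl]pyrrolidine (C6=C9 enamine of 16) | CC(C)(C)[Si](OCC1=C(N6CCCC6)[C@H]2C(C)(C)CCC[C@@]12C)(c3ccccc3)c4ccccc4
F2 | step 7 | ring-expanded cis-fused β-keto diester, enol form (C6–OH, C7–CO2Me, C8–CO2Me, C8=C9, 9-CH2OTBDPS) | CC(C)(C)[Si](OCC1=C(C(=O)OC)C(C(=O)OC)=C(O)[C@H]2C(C)(C)CCC[C@@]12C)(c3ccccc3)c4ccccc4
F3 | step 7 | cis-fused 6-oxo-8-ene 8-carboxylic acid methyl ester (C7H2, C8=C9, H5 syn to CH3-20) | CC(C)(C)[Si](OCC1=C(C(=O)OC)CC(=O)[C@H]2C(C)(C)CCC[C@@]12C)(c3ccccc3)c4ccccc4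
F4 | step 7 | trans-fused 6-oxo-8-ene 8-carboxylic acid methyl ester (H5 anti to CH3-20) | CC(C)(C)[Si](OCC1=C(C(=O)OC)CC(=O)[C@@H]2C(C)(C)CCC[C@@]12C)(c3ccccc3)c4ccccc4
F5 | step 7 | trans-fused saturated 6-keto ester with 8-CO2Me syn to CH3-20 (axial) and 9-CH2OTBDPS syn to CH3-20 | CC(C)(C)[Si](OC[C@@H]1[C@H](C(=O)OC)CC(=O)[C@@H]2C(C)(C)CCC[C@@]12C)(c3ccccc3)c4ccccc4
F6 | step 7 | trans-fused saturated 6-keto ester with 8-CO2Me anti to CH3-20 (equatorial) | CC(C)(C)[Si](OC[C@@H]1[C@@H](C(=O)OC)CC(=O)[C@@H]2C(C)(C)CCC[C@@]12C)(c3ccccc3)c4ccccc4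
F7 | step 7 | C6 enol triflate of F6 (C6=C7) | CC(C)(C)[Si](OC[C@@H]1[C@@H](C(=O)OC)C=C(OS(=O)(=O)C(F)(F)F)[C@@H]2C(C)(C)CCC[C@@]12C)(c3ccccc3)c4ccccc4
F8 | step 7 | Δ6 methyl ester (core of 24 with 8-CO2Me) | CC(C)(C)[Si](OC[C@@H]1[C@@H](C(=O)OC)C=C[C@@H]2C(C)(C)CCC[C@@]12C)(c3ccccc3)c4ccccc4
F9 | step 7 | Δ6 C17 alcohol (core of 24 with 8-CH2OH) | CC(C)(C)[Si](OC[C@@H]1[C@@H](CO)C=C[C@@H]2C(C)(C)CCC[C@@]12C)(c3ccccc3)c4ccccc4
F10 | step 8 | cross-conjugated trimethylsilyl dienol ether of 18 (C5=C6–OSiMe3, C7=C8) | CC(C)(C)[Si](OC[C@@H]1C(COCc3ccc(OC)cc3)=CC(O[Si](C)(C)C)=C2C(C)(C)CCC[C@@]12C)(c4ccccc4)c5ccccc5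
F11 | step 13 | C11 aldehyde (core of 24 with 9-CHO and 8-CH2OPMB) | O=C[C@@H]1[C@@H](COCc3ccc(OC)cc3)C=C[C@@H]2C(C)(C)CCC[C@@]12C
F12 | step 13 | methyl (E)-3-(bicyclic C9 unit)prop-2-enoate (C11=C12 enoate) | COC(=O)/C=C/[C@@H]1[C@@H](COCc3ccc(OC)cc3)C=C[C@@H]2C(C)(C)CCC[C@@]12C
F13 | step 13 | methyl 3-(bicyclic C9 unit)propanoate (C11–C13 ester) | COC(=O)CC[C@@H]1[C@@H](COCc3ccc(OC)cc3)C=C[C@@H]2C(C)(C)CCC[C@@]12C
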